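(6R,6′R)-ε,ε-Carotene has a C2 axis through the midpoint of C15=C15′. The sp2–sp2 single bonds C12–C13 and C12′–C13′ are therefore equivalent, and both trimethylcyclohexene rings (rings A and B) come from one building block. The route cuts both bonds: C16 + C8 + C16. In one pot, (E)-oct-4-ene-2,6-diyne is hydrozirconated twice, which sets C13=C14 and C13′=C14′ as E with the metal on the methyl-bearing carbons. It is then relayed to zinc and coupled twice under palladium catalysis with a (6R)-trienyl iodide made in three steps from (R)-α-ionone. The second coupling unites the C16 iodide with a C24 hexaenylzinc. The precursor is thus a small enediyne, not a polyene.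

Key step: step 5

Assumption: (R)-(+)-α-ionone 1 is bought as the enantiopure natural-grade (fermentation-derived) flavour compound and supplies both stereocentres. Positions are given in carotenoid numbering (C1–C15, C1′–C15′).

Step 1
Reactants: 1 (R)-α-ionone; 2 diethyl cyanomethylphosphonate
Product: 3 (2E,4E)-3-methyl-5-[(1R)-2,6,6-trimethylcyclohex-2-en-1-yl]penta-2,4-dienenitrile
Conditions: 2 (1.3 equiv), NaH (1.2 equiv), THF, 0 °C; then 1, 0 °C to rt; minor (2Z) isomer removed on silica gel
Reagents that add atoms: diethyl cyanomethylphosphonate 2, CCOP(=O)(CC#N)OCC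
Why: Horner–Wadsworth–Emmons olefination of the methyl ketone with a stabilised phosphonate anion should favour the E-trisubstituted C9=C10 alkene, and the preformed anion is too weak a base to remove the doubly allylic C6–H, so the (6R) centre brought in by 1 is kept.

Step 2
Reactants: 3 C15 dienenitrile
Product: 5 (2E,4E)-3-methyl-5-[(1R)-2,6,6-trimethylcyclohex-2-en-1-yl]penta-2,4-dienal, via N-diisobutylaluminio imine 4 (not isolated)
Conditions: iBu2AlH (1.2 equiv), toluene, −78 °C; then wet silica gel, 0 °C
Reagents that add atoms: water, O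
Why: Partial reduction of a nitrile with iBu2AlH stops at the N-aluminio imine 4, and mild hydrolysis then releases the dienal without touching the alkenes or C6.

Step 3
Reactants: 5 C15 dienal; 6 iodoform
Product: 7 (1E,3E,5E)-1-iodo-4-methyl-6-[(1R)-2,6,6-trimethylcyclohex-2-en-1-yl]hexa-1,3,5-triene
Conditions: CHI3 (2 equiv), CrCl2 (8 equiv), THF/1,4-dioxane, 0 °C to rt, dark
Reagents that add atoms: iodoform 6, IC(I)I
Why: In the Takai iodoolefination the geminal dichromium species formed from CHI3 and divalent chromium adds to the aldehyde and eliminates to the E-alkenyl iodide (C11=C12), under essentially neutral conditions that leave the diene and C6 alone.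

Step 4
Reactants: 8 (E)-1,2-dichloroethene; 9 propyne
Product: 10 (E)-oct-4-ene-2,6-diyne
Conditions: propyne (3 equiv), Pd(PPh3)4 (5 mol %), CuI (10 mol %), piperidine (4 equiv), THF, sealed flask, rt to 40 °C; product kept as a titrated solution
Reagents that add atoms: propyne 9, CC#C
Why: In this twofold Sonogashira coupling (E)-1,2-dichloroethene acts as a vinylene dielectrophile whose geometry is retained in both oxidative additions, which fixes C15=C15′ as E.

Step 5
Reactants: 10 (E)-oct-4-ene-2,6-diyne; 7 C16 trienyl iodide (two equivalents)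
Product: 14 (6R,6′R)-ε,ε-carotene, via bis(alkenylzirconocene chloride) 11 (not isolated), via bis(alkenylzinc chloride) 12 (not isolated), via C24 hexaenylzinc chloride 13 (not isolated)
Conditions: Cp2Zr(H)Cl (2.3 equiv), THF, rt to 40 °C, dark; solution decanted from residual solid; ZnCl2 (2.2 equiv), 0 °C; 7 (2.1 equiv), Pd(PPh3)4 (5 mol %), 0 °C to rt, dark; crystallisation
Reagents that add atoms: none
Why: Cp2Zr(H)Cl adds H and Zr syn across each alkyne of 10 with Zr on the less hindered methyl-bearing carbon (C13, C13′) to give 11, ZnCl2 relays both alkenyl groups to zinc (12), and a zerovalent palladium cycle (oxidative addition into the C12–I bond of 7, zinc-to-palladium transmetalation, reductive elimination) forms C12–C13 and then, on the C24 hexaenylzinc 13, C12′–C13′. The closest known reaction type is the hydrozirconation/Negishi alkenyl–alkenyl coupling with ZnCl2 as co-metal, which is the standard answer to α-substituted alkenylzirconocenes that couple sluggishly on their own, and here it runs in two directions on one bis-nucleophile. No ring is closed and no stereocentre is created; C6 and C6′ arrive as R in 7 and lie far from all bond-making under conditions that are neither basic nor acidic. The step needs regioselective hydrometalation, reaction at the alkynes rather than at C15=C15′, and clean geometry at five alkenes: the size difference between methyl and alkenyl, helped by equilibration with the slight excess of Cp2Zr(H)Cl, should secure the first, the inertness of a 1,2-disubstituted alkene to Cp2Zr(H)Cl the second, and the stereospecificity of syn addition, transmetalation and reductive elimination the third. The two ends of 12 are homotopic, so the couplings need no differentiation, and any trace of (6S)-iodide should end mainly in the meso diastereomer, which crystallisation should remove.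

Compound list
1 | (R)-α-ionone, (3E)-4-[(1R)-2,6,6-trimethylcyclohex-2-en-1-yl]but-3-en-2-one | CC1=CCCC(C)(C)[C@H]1/C=C/C(C)=O | starting material
2 | diethyl cyanomethylphosphonate | CCOP(=O)(CC#N)OCC | starting material
3 | (2E,4E)-3-methyl-5-[(1R)-2,6,6-trimethylcyclohex-2-en-1-yl]penta-2,4-dienenitrile | CC1=CCCC(C)(C)[C@H]1/C=C/C(C)=C/C#N | intermediate
4 | N-diisobutylaluminio imine of dienal 5 | CC1=CCCC(C)(C)[C@H]1/C=C/C(C)=C/C=N[Al](CC(C)C)CC(C)C | intermediate
5 | (2E,4E)-3-methyl-5-[(1R)-2,6,6-trimethylcyclohex-2-en-1-yl]penta-2,4-dienal | CC1=CCCC(C)(C)[C@H]1/C=C/C(C)=C/C=O | intermediate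
6 | iodoform | IC(I)I | starting material
7 | (1E,3E,5E)-1-iodo-4-methyl-6-[(1R)-2,6,6-trimethylcyclohex-2-en-1-yl]hexa-1,3,5-triene | CC1=CCCC(C)(C)[C@H]1/C=C/C(C)=C/C=C/I | intermediate
8 | (E)-1,2-dichloroethene | Cl/C=C/Cl | starting material
9 | propyne | CC#C | starting material
10 | (E)-oct-4-ene-2,6-diyne | CC#C/C=C/C#CC | intermediate
11 | (2E,4E,6E)-2,7-bis[chlorobis(cyclopentadienyl)zirconio]octa-2,4,6-triene (cyclopentadienyl rings drawn σ-bonded) | Cl[Zr](C1C=CC=C1)(C1C=CC=C1)/C(C)=C/C=C/C=C(C)/[Zr](Cl)(C1C=CC=C1)C1C=CC=C1 | intermediate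
12 | (2E,4E,6E)-2,7-bis(chlorozincio)octa-2,4,6-triene | Cl[Zn]/C(C)=C/C=C/C=C(C)/[Zn]Cl | intermediate
13 | chloro{(2E,4E,6E,8E,10E,12E)-7,11-dimethyl-13-[(1R)-2,6,6-trimethylcyclohex-2-en-1-yl]trideca-2,4,6,8,10,12-hexaen-2-yl}zinc | CC1=CCCC(C)(C)[C@H]1/C=C/C(C)=C/C=C/C(C)=C/C=C/C=C(C)/[Zn]Cl | intermediate
14 | (6R,6′R)-ε,ε-carotene, all-E | CC1=CCCC(C)(C)[C@H]1/C=C/C(C)=C/C=C/C(C)=C/C=C/C=C(C)/C=C/C=C(C)/C=C/[C@H]1C(C)=CCCC1(C)C | target

Total step count: 5. Longest linear sequence: 4 (steps 1, 2, 3 and 5).

Steps most likely to fail

Step 5. The metal may settle partly on C14 or C14′ during the double hydrozirconation. The sequence may also stall after the first coupling, or the C24 organozinc may be lost by protodemetalation. The fallback sets out from 10 and 5 and comes back at 14. The solution of 11 made from 10 is quenched with I2 to give (2E,4E,6E)-2,7-diiodoocta-2,4,6-triene F1. This compound can be freed of regioisomers by crystallisation before any chiral material is committed. Aldehyde 5 is taken by the boron variant of the Takai olefination (Cl2CHBpin, CrCl2, LiI, THF) to 2-{(1E,3E,5E)-4-methyl-6-[(1R)-2,6,6-trimethylcyclohex-2-en-1-yl]hexa-1,3,5-trien-1-yl}-4,4,5,5-tetramethyl-1,3,2-dioxaborolane F2. A twofold Suzuki–Miyaura coupling of F1 with two equivalents of F2 (Pd(PPh3)4, aqueous K3PO4, THF, dark) gives 14. The polarity of both C12–C13 unions is reversed, and the regiochemical question is settled before the carbon–carbon bonds are made.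

Step 3. The risks are poor E/Z control at C11=C12 and decay of the acid-sensitive dienal on the Lewis acidic chromium salts. The fallback sets out from 5 and comes back at 7. Colvin homologation of 5 with lithiated trimethylsilyldiazomethane (Me3SiCHN2, LiN(iPr)2, THF, −78 °C to rt) gives (6R)-1,5,5-trimethyl-6-[(1E,3E)-3-methylhexa-1,3-dien-5-yn-1-yl]cyclohex-1-ene F3. Hydrozirconation of the terminal alkyne with Cp2Zr(H)Cl gives the (E)-trienylzirconocene chloride F4. Iodinolysis with I2 then delivers 7, with the E geometry dictated by syn addition rather than by an olefination transition state.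

Step 4. The risks are stalling at the monochloroenyne, oxidative homocoupling of propyne, and loss of gaseous reagent and volatile product. The fallback sets out from 8 and comes back at 10. Twofold Sonogashira coupling of 8 with ethynyltrimethylsilane (Pd(PPh3)4, CuI, piperidine) gives the easily handled (E)-1,6-bis(trimethylsilyl)hex-3-ene-1,5-diyne F5. Desilylative lithiation with MeLi·LiBr in THF gives (E)-1,6-dilithiohex-3-ene-1,5-diyne F6, and methylation with MeI gives 10. The two terminal methyl groups are thus installed by alkylation rather than carried in by propyne.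

Further compounds
F1 | step 5 | (2E,4E,6E)-2,7-diiodoocta-2,4,6-triene | I/C(C)=C/C=C/C=C(C)/I
F2 | step 5 | 2-{(1E,3E,5E)-4-methyl-6-[(1R)-2,6,6-trimethylcyclohex-2-en-1-yl]hexa-1,3,5-trien-1-yl}-4,4,5,5-tetramethyl-1,3,2-dioxaborolane | CC1=CCCC(C)(C)[C@H]1/C=C/C(C)=C/C=C/B1OC(C)(C)C(C)(C)O1
F3 | step 3 | (6R)-1,5,5-trimethyl-6-[(1E,3E)-3-methylhexa-1,3-dien-5-yn-1-yl]cyclohex-1-ene | CC1=CCCC(C)(C)[C@H]1/C=C/C(C)=C/C#C
F4 | step 3 | chlorobis(cyclopentadienyl){(1E,3E,5E)-4-methyl-6-[(1R)-2,6,6-trimethylcyclohex-2-en-1-yl]hexa-1,3,5-trien-1-yl}zirconium | CC1=CCCC(C)(C)[C@H]1/C=C/C(C)=C/C=C/[Zr](Cl)(C1C=CC=C1)C1C=CC=C1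
F5 | step 4 | (E)-1,6-bis(trimethylsilyl)hex-3-ene-1,5-diyne | C[Si](C)(C)C#C/C=C/C#C[Si](C)(C)C
F6 | step 4 | (E)-1,6-dilithiohex-3-ene-1,5-diyne | [Li]C#C/C=C/C#C[Li]
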